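**Retrosynthetic overview**
1. Target ⇒ labda-7,13E-dien-15-ol + Meldrum's acid; allylic alcohol ⇒ (13E)-enoate ⇒ (13Z)-enol phosphate + Me2CuLi ⇒ β-keto ester.
2. Key C13–C14 disconnection: crossed Claisen condensation of the bicyclic C17 methyl ester (C1–C13 of the labdane) with the lithium enolate of tert-butyl acetate (C14–C15).
3. C7=C8 and the C8 methyl ⇒ enol triflate of a C8 ketone + MeMgBr; ketone ⇒ ozonolysis of the 8(17)-exocyclic alkene ⇒ 8α-ol.
4. C13 ester ⇒ side-chain trimming of (−)-sclareol (Lemieux–Johnson cleavage, then haloform reaction).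
5. No ring is formed: rings A and B with C5, C9 and C10 are taken intact from (−)-sclareol.

Assumption: commercial (−)-sclareol is the natural enantiomer (5S,8R,9R,10S,13R); labdane numbering is used, and every bicyclic compound keeps 5α-H, 9α-H (side chain β) and 10β-CH3 (the CIP letter at C9 changes with the C8 substituent, the geometry does not).

**Step 1**
Reactants: 1 (−)-sclareol [(13R)-labd-14-ene-8α,13-diol]
Product: 3 8α-hydroxy-14,15-dinorlabdan-13-one, via (13R)-labdane-8α,13,14,15-tetrol 2 (not isolated)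
Conditions: OsO4 (2 mol %), NaIO4 (4 equiv), THF/H2O 3:1, rt
Reagents that add atoms: none
Why: Lemieux–Johnson oxidative cleavage, in which OsO4 dihydroxylates the only alkene and periodate cleaves the resulting triol down to the C13 methyl ketone (its oxygen is the former 13-OH), leaving the ring stereocentres and the tertiary 8α-OH untouched.

**Step 2**
Reactants: 3 8α-hydroxy-14,15-dinorlabdan-13-one
Product: 5 8α-hydroxy-14,15,16-trinorlabdan-13-oic acid, via 16,16,16-tribromo-8α-hydroxy-14,15-dinorlabdan-13-one 4 (not isolated)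
Conditions: NaOBr (from Br2 and aq. NaOH), 1,4-dioxane/H2O, 0 °C → rt; then cold dil. HCl to pH 3–4
Reagents that add atoms: sodium hydroxide, [Na+].[OH-]
Why: Haloform reaction, in which the methyl group of the methyl ketone is tribrominated and then expelled by hydroxide to give the C13 carboxylic acid without touching any stereocentre.

**Step 3**
Reactants: 5 8α-hydroxy-14,15,16-trinorlabdan-13-oic acid
Product: 6 methyl 8α-hydroxy-14,15,16-trinorlabdan-13-oate
Conditions: K2CO3, MeI, DMF, rt (crude acid used at once)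
Reagents that add atoms: iodomethane, CI
Why: Carboxylate O-alkylation (SN2 on MeI) esterifies under non-acidic conditions, so the tertiary 8α-OH is neither methylated nor lactonised.

**Step 4**
Reactants: 6 methyl 8α-hydroxy-14,15,16-trinorlabdan-13-oate
Product: 8 methyl 14,15,16-trinorlabd-8(17)-en-13-oate, via methyl 8α-(chlorosulfinyloxy)-14,15,16-trinorlabdan-13-oate 7 (not isolated)
Conditions: SOCl2, pyridine, CH2Cl2, −78 °C
Reagents that add atoms: none
Why: E2 dehydration through the chlorosulfite, where the equatorial 8α leaving group has no antiperiplanar ring hydrogen in the chair, so pyridine removes a C17 methyl hydrogen and gives mainly the exocyclic alkene (minor ring-olefin isomers are removed after step 5).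

**Step 5**
Reactants: 8 methyl 14,15,16-trinorlabd-8(17)-en-13-oate
Product: 10 methyl 8-oxo-14,15,16,17-tetranorlabdan-13-oate, via secondary ozonide 9 (not isolated)
Conditions: O3, CH2Cl2, −78 °C; then Me2S, −78 °C → rt
Reagents that add atoms: ozone, [O-][O+]=O
Why: Ozonolysis with reductive work-up cleaves the only C=C to the C8 ketone, and C9 stays in its thermodynamically preferred equatorial (β side chain) configuration.

**Step 6**
Reactants: 10 methyl 8-oxo-14,15,16,17-tetranorlabdan-13-oate
Product: 12 methyl 8-(trifluoromethylsulfonyloxy)-14,15,16,17-tetranorlabd-7-en-13-oate, via potassium 7-en-8-olate 11 (not isolated)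
Conditions: KN(SiMe3)2 (1.05 equiv), THF, −78 °C; then PhNTf2, −78 → 0 °C; cold 1 M HCl
Reagents that add atoms: N-phenylbis(trifluoromethanesulfonimide), O=S(=O)(N(c1ccccc1)S(=O)(=O)C(F)(F)F)C(F)(F)F
Why: Kinetic enolate formation and O-triflation, in which the bulky amide base deprotonates the unhindered C7 methylene rather than the C9 methine next to quaternary C10 or the less acidic ester α-CH2, fixing the double bond at C7=C8.

**Step 7**
Reactants: 12 methyl 8-(trifluoromethylsulfonyloxy)-14,15,16,17-tetranorlabd-7-en-13-oate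
Product: 13 methyl 14,15,16-trinorlabd-7-en-13-oate
Conditions: MeMgBr (1.5 equiv), Fe(acac)3 (5 mol %), THF/NMP, −30 °C
Reagents that add atoms: methylmagnesium bromide, C[Mg]Br
Why: Iron-catalysed Kumada-type cross-coupling replaces the triflate by methyl with the double bond position retained, and at −30 °C it is much faster than Grignard addition to the methyl ester.

**Step 8**
Reactants: 13 methyl 14,15,16-trinorlabd-7-en-13-oate; 14 tert-butyl acetate
Product: 16 tert-butyl 13-oxo-16-norlabd-7-en-15-oate, via lithium enolate of tert-butyl acetate 15 (not isolated)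
Conditions: LiN(i-Pr)2 (3.1 equiv), 14 (3.2 equiv), THF, −78 °C; then 13, −78 → −20 °C; cold 1 M HCl
Reagents that add atoms: none
Why: Crossed Claisen condensation forms the key C13–C14 bond, because the preformed, non-self-condensing tert-butyl acetate enolate acylates on the methyl ester and the β-keto ester is then shielded from further attack as its enolate (no stereocentre is involved).

**Step 9**
Reactants: 16 tert-butyl 13-oxo-16-norlabd-7-en-15-oate
Product: 18 tert-butyl (13Z)-13-(diethoxyphosphoryloxy)-16-norlabda-7,13-dien-15-oate, via sodium (13Z)-enolate 17 (not isolated)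
Conditions: NaH, Et2O, 0 °C; then ClP(O)(OEt)2, 0 °C → rt
Reagents that add atoms: diethyl chlorophosphate, CCOP(=O)(Cl)OCC
Why: Enol phosphate formation by the Weiler protocol, in which the sodium enolate is chelated between both carbonyl oxygens in ether, so O-phosphorylation gives the (Z)-enol phosphate.

**Step 10**
Reactants: 18 tert-butyl (13Z)-13-(diethoxyphosphoryloxy)-16-norlabda-7,13-dien-15-oate
Product: 19 tert-butyl labda-7,13E-dien-15-oate
Conditions: Me2CuLi (2.5 equiv, from MeLi and CuI), Et2O, −78 → −45 °C; cold 1 M HCl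
Reagents that add atoms: lithium dimethylcuprate, [Li+].C[Cu-]C (made from methyllithium, [Li]C)
Why: Cuprate addition–elimination on the enol phosphate (Weiler coupling) replaces the phosphate by methyl with retention of geometry, which turns the (13Z)-enol phosphate into the (13E)-trisubstituted enoate.

**Step 11**
Reactants: 19 tert-butyl labda-7,13E-dien-15-oate
Product: 21 labda-7,13E-dien-15-ol, via labda-7,13E-dien-15-al 20 (not isolated)
Conditions: i-Bu2AlH (3 equiv), CH2Cl2, −78 → 0 °C; aq. potassium sodium tartrate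
Reagents that add atoms: none
Why: 1,2-Reduction of the α,β-unsaturated ester by i-Bu2AlH through the aldehyde gives the allylic alcohol without touching either trisubstituted alkene or the 13E geometry.

**Step 12**
Reactants: 21 labda-7,13E-dien-15-ol; 22 Meldrum's acid (2,2-dimethyl-1,3-dioxane-4,6-dione)
Product: 23 labda-7,13E-dien-15-yl hydrogen malonate (target)
Conditions: 22 (1.2 equiv), toluene, 90 °C
Reagents that add atoms: none
Why: Ring-opening acylation (alcoholysis) of Meldrum's acid by the primary allylic alcohol gives the malonic half ester directly with loss of acetone, under conditions too mild to isomerise the alkenes or disturb C5, C9 and C10.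

**Compound list**
1 | (−)-sclareol [(5S,8R,9R,10S,13R)-labd-14-ene-8α,13-diol] | C[C@@]1(O)CC[C@H]2C(C)(C)CCC[C@]2(C)[C@H]1CC[C@@](C)(O)C=C | starting material
2 | (13R)-labdane-8α,13,14,15-tetrol (C14 epimers) | C[C@@]1(O)CC[C@H]2C(C)(C)CCC[C@]2(C)[C@H]1CC[C@@](C)(O)C(O)CO | intermediate (not isolated)
3 | (5S,8R,9R,10S)-8α-hydroxy-14,15-dinorlabdan-13-one | C[C@@]1(O)CC[C@H]2C(C)(C)CCC[C@]2(C)[C@H]1CCC(C)=O | intermediate
4 | 16,16,16-tribromo-8α-hydroxy-14,15-dinorlabdan-13-one | C[C@@]1(O)CC[C@H]2C(C)(C)CCC[C@]2(C)[C@H]1CCC(=O)C(Br)(Br)Br | intermediate (not isolated)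
5 | (5S,8R,9R,10S)-8α-hydroxy-14,15,16-trinorlabdan-13-oic acid | C[C@@]1(O)CC[C@H]2C(C)(C)CCC[C@]2(C)[C@H]1CCC(=O)O | intermediate
6 | methyl (5S,8R,9R,10S)-8α-hydroxy-14,15,16-trinorlabdan-13-oate | C[C@@]1(O)CC[C@H]2C(C)(C)CCC[C@]2(C)[C@H]1CCC(=O)OC | intermediate
7 | methyl 8α-(chlorosulfinyloxy)-14,15,16-trinorlabdan-13-oate | C[C@@]1(OS(=O)Cl)CC[C@H]2C(C)(C)CCC[C@]2(C)[C@H]1CCC(=O)OC | intermediate (not isolated)
8 | methyl (5S,9S,10S)-14,15,16-trinorlabd-8(17)-en-13-oate | C=C1CC[C@H]2C(C)(C)CCC[C@]2(C)[C@H]1CCC(=O)OC | intermediate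
9 | secondary ozonide of 8 (1,2,4-trioxolane spiro at C8, C17 as ring CH2) | C1OOC2(O1)CC[C@H]3C(C)(C)CCC[C@]3(C)[C@H]2CCC(=O)OC | intermediate (not isolated)
10 | methyl (5S,9R,10S)-8-oxo-14,15,16,17-tetranorlabdan-13-oate | O=C1CC[C@H]2C(C)(C)CCC[C@]2(C)[C@H]1CCC(=O)OC | intermediate
11 | potassium 13-methoxy-13-oxo-14,15,16,17-tetranorlabd-7-en-8-olate | [K+].[O-]C1=CC[C@H]2C(C)(C)CCC[C@]2(C)[C@H]1CCC(=O)OC | intermediate (not isolated)
12 | methyl (5S,9R,10S)-8-(trifluoromethylsulfonyloxy)-14,15,16,17-tetranorlabd-7-en-13-oate | O=S(=O)(OC1=CC[C@H]2C(C)(C)CCC[C@]2(C)[C@H]1CCC(=O)OC)C(F)(F)F | intermediate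
13 | methyl (5S,9S,10S)-14,15,16-trinorlabd-7-en-13-oate | CC1=CC[C@H]2C(C)(C)CCC[C@]2(C)[C@H]1CCC(=O)OC | intermediate
14 | tert-butyl acetate | CC(=O)OC(C)(C)C | starting material
15 | lithium enolate of tert-butyl acetate (lithium 1-tert-butoxyethen-1-olate) | [Li+].[O-]C(=C)OC(C)(C)C | intermediate (not isolated)
16 | tert-butyl (5S,9S,10S)-13-oxo-16-norlabd-7-en-15-oate | CC1=CC[C@H]2C(C)(C)CCC[C@]2(C)[C@H]1CCC(=O)CC(=O)OC(C)(C)C | intermediate
17 | sodium (13Z)-15-tert-butoxy-15-oxo-16-norlabda-7,13-dien-13-olate | [Na+].CC1=CC[C@H]2C(C)(C)CCC[C@]2(C)[C@H]1CC/C([O-])=C/C(=O)OC(C)(C)C | intermediate (not isolated)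
18 | tert-butyl (5S,9S,10S,13Z)-13-(diethoxyphosphoryloxy)-16-norlabda-7,13-dien-15-oate | CC1=CC[C@H]2C(C)(C)CCC[C@]2(C)[C@H]1CC/C(OP(=O)(OCC)OCC)=C/C(=O)OC(C)(C)C | intermediate
19 | tert-butyl (5S,9S,10S)-labda-7,13E-dien-15-oate | CC1=CC[C@H]2C(C)(C)CCC[C@]2(C)[C@H]1CC/C(C)=C/C(=O)OC(C)(C)C | intermediate
20 | labda-7,13E-dien-15-al | CC1=CC[C@H]2C(C)(C)CCC[C@]2(C)[C@H]1CC/C(C)=C/C=O | intermediate (not isolated)
21 | (5S,9S,10S)-labda-7,13E-dien-15-ol | CC1=CC[C@H]2C(C)(C)CCC[C@]2(C)[C@H]1CC/C(C)=C/CO | intermediate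
22 | Meldrum's acid (2,2-dimethyl-1,3-dioxane-4,6-dione) | CC1(C)OC(=O)CC(=O)O1 | starting material
23 | (5S,9S,10S)-labda-7,13E-dien-15-yl hydrogen malonate; 3-{[(2E)-3-methyl-5-[(1S,4aS,8aS)-2,5,5,8a-tetramethyl-1,4,4a,5,6,7,8,8a-octahydronaphthalen-1-yl]pent-2-en-1-yl]oxy}-3-oxopropanoic acid | CC1=CC[C@H]2C(C)(C)CCC[C@]2(C)[C@H]1CC/C(C)=C/COC(=O)CC(=O)O | target

**Step count**
Total steps: 12. Longest linear sequence: 12 steps (1 → 23); 14 and 22 are used as bought.

**Three steps most likely to fail**

Step 4 (exocyclic dehydration). The chlorosulfite may give too much ring olefin, tertiary chloride or lactone. The fallback sets out from 6. Acetylation of the tertiary alcohol (AcCl, N,N-dimethylaniline, CH2Cl2, 40 °C) gives methyl 8α-acetoxy-14,15,16-trinorlabdan-13-oate F1. Thermal syn-elimination of F1 (2,4,6-collidine, reflux) gives mainly the exocyclic alkene, because the methyl hydrogens reach the cyclic transition state most easily. It comes back to the route at 8.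

Step 6 (kinetic enol triflate beside an ester). Partial enolisation at C9 or at the ester α-carbon would erode yield or regiochemistry. The fallback sets out from 6 and comes back at 13, skipping steps 4 to 7. Acid-induced E1 dehydration (cat. H2SO4 in MeOH, or p-TsOH·H2O in toluene at 80 °C) loses H7 from the C8 cation preferentially and gives 13 as the main olefin. The minor 8(9)- and 8(17)-isomers are removed on AgNO3-impregnated silica. This is less regiodefined than the main route, which is why it is only the reserve. It makes no compound outside the compound list (F0).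

Step 8 (crossed Claisen condensation). Proton transfer from the enolisable methyl ester to the acetate enolate can return 13 instead of acylating it. The fallback sets out from 13. Saponification (LiOH, THF/H2O) gives 14,15,16-trinorlabd-7-en-13-oic acid F2. 1,1'-Carbonyldiimidazole in THF converts it to 1-(14,15,16-trinorlabd-7-en-13-oyl)imidazole F3. F3 is C-acylated by Mg(O2CCH2CO2t-Bu)2 (from mono-tert-butyl malonate, MgCl2 and Et3N, THF, rt) to give tert-butyl hydrogen 2-(14,15,16-trinorlabd-7-en-13-oyl)malonate F4. F4 decarboxylates on mild acidic work-up (aq. citric acid), and the sequence comes back to the route at 16.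

**Further compounds**
F1 | step 4 | methyl 8α-acetoxy-14,15,16-trinorlabdan-13-oate | C[C@@]1(OC(C)=O)CC[C@H]2C(C)(C)CCC[C@]2(C)[C@H]1CCC(=O)OC
F0 | step 6 | none | none
F2 | step 8 | 14,15,16-trinorlabd-7-en-13-oic acid | CC1=CC[C@H]2C(C)(C)CCC[C@]2(C)[C@H]1CCC(=O)O
F3 | step 8 | 1-(14,15,16-trinorlabd-7-en-13-oyl)imidazole | CC1=CC[C@H]2C(C)(C)CCC[C@]2(C)[C@H]1CCC(=O)n1ccnc1
F4 | step 8 | tert-butyl hydrogen 2-(14,15,16-trinorlabd-7-en-13-oyl)malonate | CC1=CC[C@H]2C(C)(C)CCC[C@]2(C)[C@H]1CCC(=O)C(C(=O)O)C(=O)OC(C)(C)C
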